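**Plan**

1. Retrosynthesis: the three phenols are masked as methoxymethyl (MOM) ethers. Both C3–CH3 bonds of the two (6E)-3,7,11-trimethyldodeca-1,6,10-trien-3-yl arms are cut together (allylic phosphates + Me2Zn). Then follow the two aryl–C3 bonds (aryl boronate + enol triflate), the C4–C5 bond of the arm chain (acetoacetate dianion + geranyl bromide) and the diaryl ether C–O bond (SNAr).
2. Forward: no ring is formed, both benzene rings are bought. Ring B (two hydroxyls) and ring A (one hydroxyl) are joined through the ether oxygen. The arm on ring A is attached as a Z enoate, then the arm on ring B as an E enoate. Reduction, phosphorylation, twofold methylation and MOM removal complete the chain.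
3. Enabling feature: the quaternary carbons C3 on ring A and C3 on ring B carry the same four groups (aryl, vinyl, methyl, 4,8-dimethylnona-3,7-dienyl) but are R on ring A and S on ring B. A Z allylic arm on ring A and an E allylic arm on ring B can therefore be methylated by one catalyst enantiomer.
4. Stereochemistry: the 2Z/2E geometries come from stereodefined enol triflates and stereoretentive Suzuki–Miyaura couplings, the absolute configuration from a chiral carbene–copper catalyst, the 6E olefins from geranyl bromide.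
5. MOM ethers are used because the vicinal pair of aryl methyl ethers that ring B would otherwise carry cannot be counted on to cleave completely under conditions the polyene survives.

Key step: step 16

Assumption: the sense of induction of the chiral carbene precursor L (a C1-symmetric 4,5-diphenylimidazolinium salt with an N-(2-sulfonatophenyl) and an N-mesityl group) is calibrated once on a simple (E)-γ-aryl-γ-alkyl allylic phosphate; "L" is the enantiomer that places methyl on the olefin face that is Re at C2 of an arm, "ent-L" its mirror image.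

**Route**

Step 1
Reactants: 1 5-chloro-2-hydroxy-3-methoxybenzaldehyde
Product: 2 5-chloro-2,3-dihydroxybenzaldehyde
Conditions: BBr3, CH2Cl2, −78 °C → rt; H2O
Reagents that add atoms: none
Why: Lewis-acid ether cleavage, in which bromide attacks the O-methyl group of the boron–ether adduct, frees the second phenol, and the aldehyde is returned unchanged on hydrolysis.

Step 2
Reactants: 2 5-chloro-2,3-dihydroxybenzaldehyde
Product: 3 5-chloro-2,3-bis(methoxymethoxy)benzaldehyde
Conditions: NaH, DMF, 0 °C; MOMCl, 0 °C → rt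
Reagents that add atoms: chloromethyl methyl ether (MOMCl), COCCl
Why: Williamson-type O-alkylation of the catechol dianion with the reactive α-chloro ether caps both phenols, so that the hydroxyl unmasked in step 3 is the only nucleophile in step 5.

Step 3
Reactants: 3 5-chloro-2,3-bis(methoxymethoxy)benzaldehyde
Product: 5 5-chloro-2,3-bis(methoxymethoxy)phenol, via aryl formate 4 (not isolated)
Conditions: mCPBA, CH2Cl2, 0 °C → rt; aq NaHCO3 wash; K2CO3 (cat.), MeOH, rt
Reagents that add atoms: 3-chloroperoxybenzoic acid (mCPBA), OOC(=O)c1cccc(Cl)c1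
Why: Baeyer–Villiger oxidation of the electron-rich ortho-alkoxy benzaldehyde should proceed with aryl migration (Dakin-type outcome) to the formate, which methanolysis cleaves, while the MOM acetals and the aryl chloride tolerate the weak acid at room temperature.

Step 4
Reactants: 6 2-fluoro-5-nitrophenol
Product: 7 1-fluoro-2-(methoxymethoxy)-4-nitrobenzene
Conditions: MOMCl, i-Pr2NEt, CH2Cl2, 0 °C → rt
Reagents that add atoms: chloromethyl methyl ether (MOMCl), COCCl
Why: Williamson-type O-alkylation of the acidic nitrophenol under amine base gives the MOM ether without touching the activated fluoride.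

Step 5
Reactants: 5 5-chloro-2,3-bis(methoxymethoxy)phenol; 7 1-fluoro-2-(methoxymethoxy)-4-nitrobenzene
Product: 8 5-chloro-1,2-bis(methoxymethoxy)-3-[2-(methoxymethoxy)-4-nitrophenoxy]benzene (ring A = nitro ring, ring B = chloro ring)
Conditions: K2CO3, DMF, 80 °C
Reagents that add atoms: none
Why: Nucleophilic aromatic substitution (SNAr) in which the phenoxide of 5 displaces the fluoride para to the nitro group; the unactivated chloride is inert and the absence of a free ortho-hydroxyl rules out a Smiles rearrangement.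

Step 6
Reactants: 8 5-chloro-1,2-bis(methoxymethoxy)-3-[2-(methoxymethoxy)-4-nitrophenoxy]benzene
Product: 9 4-[5-chloro-2,3-bis(methoxymethoxy)phenoxy]-3-(methoxymethoxy)aniline
Conditions: H2 (1 atm), sulfided Pt/C, EtOAc, rt
Reagents that add atoms: none
Why: Catalytic hydrogenation of the nitro group over sulfided platinum, which is poisoned against hydrodechlorination, should give the aniline with the aryl chloride, the diaryl ether and the MOM acetals intact.

Step 7
Reactants: 9 4-[5-chloro-2,3-bis(methoxymethoxy)phenoxy]-3-(methoxymethoxy)aniline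
Product: 11 2-{4-[5-chloro-2,3-bis(methoxymethoxy)phenoxy]-3-(methoxymethoxy)phenyl}-4,4,5,5-tetramethyl-1,3,2-dioxaborolane, via arenediazonium tert-butoxide 10 (not isolated)
Conditions: t-BuONO, B2pin2, (PhCO2)2 (cat.), MeCN, rt
Reagents that add atoms: bis(pinacolato)diboron (B2pin2), CC1(C)OB(OC1(C)C)B1OC(C)(C)C(C)(C)O1
Why: Sandmeyer-type borylation, in which neutral diazotisation by the alkyl nitrite and radical C–B bond formation with B2pin2 replace NH2 by the boronate at the same carbon, in an acid-free medium that spares the MOM groups.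

Step 8
Reactants: 12 ethyl acetoacetate; 13 geranyl bromide
Product: 15 ethyl (6E)-7,11-dimethyl-3-oxododeca-6,10-dienoate, via acetoacetate dianion 14 (not isolated)
Conditions: NaH, THF, 0 °C; n-BuLi, 0 °C; 13, 0 °C → rt; 1 M HCl
Reagents that add atoms: none
Why: γ-Alkylation of the acetoacetate dianion, whose more basic terminal carbanion attacks the primary allylic bromide by SN2, so the 2E olefin of the geranyl unit becomes the 6E olefin of the product.

Step 9
Reactants: 15 ethyl (6E)-7,11-dimethyl-3-oxododeca-6,10-dienoate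
Product: 16 ethyl (2Z,6E)-7,11-dimethyl-3-(trifluoromethylsulfonyloxy)dodeca-2,6,10-trienoate (OTf cis to the ester)
Conditions: Tf2O, sat. aq LiOH, toluene, 5–10 °C
Reagents that add atoms: trifluoromethanesulfonic anhydride (Tf2O), O=S(=O)(OS(=O)(=O)C(F)(F)F)C(F)(F)F
Why: O-Triflation of the lithium-chelated enolate under biphasic conditions should give the enol triflate with the triflate cis to the ester (2Z).

Step 10
Reactants: 15 ethyl (6E)-7,11-dimethyl-3-oxododeca-6,10-dienoate
Product: 17 ethyl (2E,6E)-7,11-dimethyl-3-(trifluoromethylsulfonyloxy)dodeca-2,6,10-trienoate (OTf trans to the ester)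
Conditions: Tf2O, aq Me4NOH, hexane, 5–10 °C
Reagents that add atoms: trifluoromethanesulfonic anhydride (Tf2O), O=S(=O)(OS(=O)(=O)C(F)(F)F)C(F)(F)F
Why: O-Triflation of the enolate paired with the non-coordinating tetramethylammonium ion, which adopts the extended dipole-minimised geometry, should give the isomer with the triflate trans to the ester (2E).

Step 11
Reactants: 11 2-{4-[5-chloro-2,3-bis(methoxymethoxy)phenoxy]-3-(methoxymethoxy)phenyl}-4,4,5,5-tetramethyl-1,3,2-dioxaborolane; 16 ethyl (2Z,6E)-7,11-dimethyl-3-(trifluoromethylsulfonyloxy)dodeca-2,6,10-trienoate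
Product: 18 ethyl (2Z,6E)-3-{4-[5-chloro-2,3-bis(methoxymethoxy)phenoxy]-3-(methoxymethoxy)phenyl}-7,11-dimethyldodeca-2,6,10-trienoate
Conditions: Pd(PPh3)4 (5 mol %), K3PO4, THF/H2O, 50 °C
Reagents that add atoms: none
Why: Suzuki–Miyaura coupling, in which oxidative addition of zerovalent palladium into the vinyl C–OTf bond and reductive elimination both retain configuration, places ring A cis to the ester (2Z), and the aryl chloride on ring B does not react with the triphenylphosphine catalyst at this temperature.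

Step 12
Reactants: 18 ethyl (2Z,6E)-3-{4-[5-chloro-2,3-bis(methoxymethoxy)phenoxy]-3-(methoxymethoxy)phenyl}-7,11-dimethyldodeca-2,6,10-trienoate
Product: 19 ethyl (2Z,6E)-3-{4-[2,3-bis(methoxymethoxy)-5-(4,4,5,5-tetramethyl-1,3,2-dioxaborolan-2-yl)phenoxy]-3-(methoxymethoxy)phenyl}-7,11-dimethyldodeca-2,6,10-trienoate
Conditions: B2pin2, Pd2(dba)3, XPhos, KOAc, 1,4-dioxane, 100 °C
Reagents that add atoms: bis(pinacolato)diboron (B2pin2), CC1(C)OB(OC1(C)C)B1OC(C)(C)C(C)(C)O1
Why: Miyaura borylation, in which the electron-rich biaryl phosphine lets zerovalent palladium insert into the aryl chloride and acetate-assisted transmetalation with B2pin2 delivers the boronate, leaves the trisubstituted Z enoate and the isolated olefins as spectators.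

Step 13
Reactants: 19 ethyl (2Z,6E)-3-{4-[2,3-bis(methoxymethoxy)-5-(4,4,5,5-tetramethyl-1,3,2-dioxaborolan-2-yl)phenoxy]-3-(methoxymethoxy)phenyl}-7,11-dimethyldodeca-2,6,10-trienoate; 17 ethyl (2E,6E)-7,11-dimethyl-3-(trifluoromethylsulfonyloxy)dodeca-2,6,10-trienoate
Product: 20 ethyl (2Z,6E)-3-{4-[5-((2E,6E)-1-ethoxy-7,11-dimethyl-1-oxododeca-2,6,10-trien-3-yl)-2,3-bis(methoxymethoxy)phenoxy]-3-(methoxymethoxy)phenyl}-7,11-dimethyldodeca-2,6,10-trienoate (Z enoate on ring A, E enoate on ring B)
Conditions: Pd(PPh3)4 (5 mol %), K3PO4, THF/H2O, 50 °C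
Reagents that add atoms: none
Why: A second stereoretentive Suzuki–Miyaura coupling places ring B trans to the ester (2E), while the Z enoate on ring A is untouched.

Step 14
Reactants: 20 the Z,E diester
Product: 21 (2Z,6E)-3-{4-[5-((2E,6E)-1-hydroxy-7,11-dimethyldodeca-2,6,10-trien-3-yl)-2,3-bis(methoxymethoxy)phenoxy]-3-(methoxymethoxy)phenyl}-7,11-dimethyldodeca-2,6,10-trien-1-ol
Conditions: i-Bu2AlH (5 equiv), CH2Cl2, −78 → −20 °C; aq potassium sodium tartrate
Reagents that add atoms: none
Why: 1,2-Reduction of both α,β-unsaturated esters by the aluminium hydride should give the two allylic alcohols with the 2Z and 2E geometries unchanged, and acetals, diaryl ether and isolated olefins are inert to it.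

Step 15
Reactants: 21 the Z,E diol
Product: 22 bis(diethyl phosphate) of diol 21, namely diethyl (2Z,6E)-3-{4-[5-((2E,6E)-1-(diethoxyphosphoryloxy)-7,11-dimethyldodeca-2,6,10-trien-3-yl)-2,3-bis(methoxymethoxy)phenoxy]-3-(methoxymethoxy)phenyl}-7,11-dimethyldodeca-2,6,10-trien-1-yl phosphate
Conditions: ClP(O)(OEt)2, Et3N, DMAP (cat.), CH2Cl2, 0 °C; filtration through Et3N-washed silica, used at once
Reagents that add atoms: diethyl chlorophosphate, CCOP(=O)(Cl)OCC
Why: O-Phosphorylation of the two primary allylic alcohols under nucleophilic catalysis installs the leaving groups, and the basic medium and base-washed silica suppress ionisation of the electron-rich allylic phosphates.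

Step 16
Reactants: 22 the Z,E bis(diethyl phosphate); 23 dimethylzinc
Product: 24 1,2-bis(methoxymethoxy)-3-{2-(methoxymethoxy)-4-[(3R,6E)-3,7,11-trimethyldodeca-1,6,10-trien-3-yl]phenoxy}-5-[(3S,6E)-3,7,11-trimethyldodeca-1,6,10-trien-3-yl]benzene
Conditions: L (11 mol %), Me2Zn (6 equiv), THF, rt, 15 min; Cu(OTf)2 (10 mol %); 22, −30 → −15 °C; aq NH4Cl/HCl
Reagents that add atoms: dimethylzinc (23), C[Zn]C
Why: Me2Zn deprotonates L and reduces Cu(OTf)2 to monovalent copper, giving a carbene-bound methylcopper species that coordinates the C2=C3 bond of each arm, expels the phosphate from C1 in an anti SN2' oxidative addition to a trivalent σ-allylcopper at C3 and reductively eliminates there, which forms the C3–CH3 bond and leaves C1=C2 as the vinyl group. The closest known reaction type is the copper-catalysed enantioselective allylic substitution of γ-aryl-γ-alkyl allylic phosphates with dialkylzinc reagents that builds all-carbon quaternary centres; it is applied here at two sites of one molecule, and no ring is closed. The centre on ring A is set by catalyst-controlled methyl delivery to the C3 Si face of the Z arm and the centre on ring B by delivery to the C3 Re face of the E arm; seen from C2 these are the same face (Re), so one ligand enantiomer should serve both and the R/S pairing follows from the Z/E geometries fixed in steps 9 to 13. The step needs SN2' over SN2 selectivity, which the carbene–copper catalyst and the phosphate leaving group provide, and independent facial control at two sites, which the rigid diaryl ether spacer between the arms allows. MOM acetals, the diaryl ether and the isolated trisubstituted olefins should not react with Me2Zn at −15 °C.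

Step 17
Reactants: 24 the tris(MOM) ether
Product: 25 3-{2-hydroxy-4-[(3R,6E)-3,7,11-trimethyldodeca-1,6,10-trien-3-yl]phenoxy}-5-[(3S,6E)-3,7,11-trimethyldodeca-1,6,10-trien-3-yl]benzene-1,2-diol (CNP0230356.1)
Conditions: TsOH·H2O (0.3 equiv), MeOH/THF, 40 °C, argon
Reagents that add atoms: none
Why: Acid-catalysed acetal exchange with methanol should cleave the three aryl MOM ethers as dimethoxymethane under conditions too mild to protonate the trisubstituted olefins, and the two quaternary stereocentres carry no bond that can ionise or epimerise.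

**Compound list**

1 | 5-chloro-2-hydroxy-3-methoxybenzaldehyde | COc1cc(Cl)cc(C=O)c1O | starting material
2 | 5-chloro-2,3-dihydroxybenzaldehyde | O=Cc1cc(Cl)cc(O)c1O | intermediate
3 | 5-chloro-2,3-bis(methoxymethoxy)benzaldehyde | COCOc1cc(Cl)cc(C=O)c1OCOC | intermediate
4 | 5-chloro-2,3-bis(methoxymethoxy)phenyl formate (not isolated) | O=COc1cc(Cl)cc(OCOC)c1OCOC | intermediate
5 | 5-chloro-2,3-bis(methoxymethoxy)phenol | COCOc1cc(Cl)cc(O)c1OCOC | intermediate
6 | 2-fluoro-5-nitrophenol | Oc1cc([N+](=O)[O-])ccc1F | starting material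
7 | 1-fluoro-2-(methoxymethoxy)-4-nitrobenzene | COCOc1cc([N+](=O)[O-])ccc1F | intermediate
8 | 5-chloro-1,2-bis(methoxymethoxy)-3-[2-(methoxymethoxy)-4-nitrophenoxy]benzene | COCOc1cc(Cl)cc(Oc2ccc([N+](=O)[O-])cc2OCOC)c1OCOC | intermediate
9 | 4-[5-chloro-2,3-bis(methoxymethoxy)phenoxy]-3-(methoxymethoxy)aniline | COCOc1cc(Cl)cc(Oc2ccc(N)cc2OCOC)c1OCOC | intermediate
10 | 4-[5-chloro-2,3-bis(methoxymethoxy)phenoxy]-3-(methoxymethoxy)benzenediazonium tert-butoxide (not isolated) | COCOc1cc(Cl)cc(Oc2ccc([N+]#N)cc2OCOC)c1OCOC.CC(C)(C)[O-] | intermediate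
11 | 2-{4-[5-chloro-2,3-bis(methoxymethoxy)phenoxy]-3-(methoxymethoxy)phenyl}-4,4,5,5-tetramethyl-1,3,2-dioxaborolane | COCOc1cc(Cl)cc(Oc2ccc(B3OC(C)(C)C(C)(C)O3)cc2OCOC)c1OCOC | intermediate
12 | ethyl acetoacetate | CCOC(=O)CC(C)=O | starting material
13 | geranyl bromide, (2E)-1-bromo-3,7-dimethylocta-2,6-diene | CC(C)=CCC/C(C)=C/CBr | starting material
14 | sodium lithium dianion of ethyl acetoacetate (not isolated) | [Na+].[Li+].C=C([O-])C=C([O-])OCC | intermediate
15 | ethyl (6E)-7,11-dimethyl-3-oxododeca-6,10-dienoate | CCOC(=O)CC(=O)CC/C=C(\C)CCC=C(C)C | intermediate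
16 | ethyl (2Z,6E)-7,11-dimethyl-3-(trifluoromethylsulfonyloxy)dodeca-2,6,10-trienoate | CCOC(=O)/C=C(\OS(=O)(=O)C(F)(F)F)CC/C=C(\C)CCC=C(C)C | intermediate
17 | ethyl (2E,6E)-7,11-dimethyl-3-(trifluoromethylsulfonyloxy)dodeca-2,6,10-trienoate | CCOC(=O)/C=C(/OS(=O)(=O)C(F)(F)F)CC/C=C(\C)CCC=C(C)C | intermediate
18 | ethyl (2Z,6E)-3-{4-[5-chloro-2,3-bis(methoxymethoxy)phenoxy]-3-(methoxymethoxy)phenyl}-7,11-dimethyldodeca-2,6,10-trienoate | CCOC(=O)/C=C(\c1ccc(Oc2cc(Cl)cc(OCOC)c2OCOC)c(OCOC)c1)CC/C=C(\C)CCC=C(C)C | intermediate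
19 | ethyl (2Z,6E)-3-{4-[2,3-bis(methoxymethoxy)-5-(4,4,5,5-tetramethyl-1,3,2-dioxaborolan-2-yl)phenoxy]-3-(methoxymethoxy)phenyl}-7,11-dimethyldodeca-2,6,10-trienoate | CCOC(=O)/C=C(\c1ccc(Oc2cc(B3OC(C)(C)C(C)(C)O3)cc(OCOC)c2OCOC)c(OCOC)c1)CC/C=C(\C)CCC=C(C)C | intermediate
20 | diester with the (2Z,6E) enoate arm on ring A and the (2E,6E) enoate arm on ring B, tris(MOM) ether | CCOC(=O)/C=C(\c1ccc(Oc2cc(/C(CC/C=C(\C)CCC=C(C)C)=C/C(=O)OCC)cc(OCOC)c2OCOC)c(OCOC)c1)CC/C=C(\C)CCC=C(C)C | intermediate
21 | diol with the (2Z,6E) allylic alcohol arm on ring A and the (2E,6E) arm on ring B, tris(MOM) ether | OC/C=C(\c1ccc(Oc2cc(/C(CC/C=C(\C)CCC=C(C)C)=C/CO)cc(OCOC)c2OCOC)c(OCOC)c1)CC/C=C(\C)CCC=C(C)C | intermediate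
22 | bis(diethyl phosphate) of diol 21, Z arm on ring A and E arm on ring B | CCOP(=O)(OCC)OC/C=C(\c1ccc(Oc2cc(/C(CC/C=C(\C)CCC=C(C)C)=C/COP(=O)(OCC)OCC)cc(OCOC)c2OCOC)c(OCOC)c1)CC/C=C(\C)CCC=C(C)C | intermediate
23 | dimethylzinc | C[Zn]C | starting material
24 | 1,2-bis(methoxymethoxy)-3-{2-(methoxymethoxy)-4-[(3R,6E)-3,7,11-trimethyldodeca-1,6,10-trien-3-yl]phenoxy}-5-[(3S,6E)-3,7,11-trimethyldodeca-1,6,10-trien-3-yl]benzene | C=C[C@@](C)(CC/C=C(\C)CCC=C(C)C)c1ccc(Oc2cc([C@](C)(C=C)CC/C=C(\C)CCC=C(C)C)cc(OCOC)c2OCOC)c(OCOC)c1 | intermediate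
25 | 3-{2-hydroxy-4-[(3R,6E)-3,7,11-trimethyldodeca-1,6,10-trien-3-yl]phenoxy}-5-[(3S,6E)-3,7,11-trimethyldodeca-1,6,10-trien-3-yl]benzene-1,2-diol (CNP0230356.1) | C=C[C@@](C)(CC/C=C(\C)CCC=C(C)C)c1ccc(Oc2cc([C@](C)(C=C)CC/C=C(\C)CCC=C(C)C)cc(O)c2O)c(O)c1 | target

**Step count**

Total: 17 steps. Longest linear sequence: 13 steps (steps 1, 2, 3, 5, 6, 7, 11, 12, 13, 14, 15, 16, 17 from compound 1).

**Steps most likely to fail**

Step 16. The Z arm, whose aryl group is twisted out of the olefin plane by allylic strain, may be methylated with weak facial discrimination, or the second site may turn over slowly. Ionisation of the bis-phosphate before methylation would erode the olefin geometries with the same result. In each case diastereomers of 24 would form that are unlikely to be separable. Fallback: both arms are built with E geometry, the geometry for which this substitution is best established, and are methylated one after the other with the two enantiomers of L. Setting out from boronate 11, Suzuki–Miyaura coupling with E triflate 17 (Pd(PPh3)4, K3PO4, THF/H2O) should give the ring A (2E)-enoate F1. Reduction with i-Bu2AlH gives the allylic alcohol F2, and ClP(O)(OEt)2 with Et3N gives the monophosphate F3. Cu(OTf)2, ent-L and Me2Zn 23 then place methyl on the C3 Si face of this E arm and give the (R)-configured aryl chloride F4, whose enantiomeric purity can be assayed before going on. Miyaura borylation (B2pin2, Pd2(dba)3, XPhos, KOAc) gives the boronate F5, a second coupling with 17 gives the ring B (2E)-enoate F6, i-Bu2AlH gives the alcohol F7 and phosphorylation gives the phosphate F8. Cu(OTf)2, L and Me2Zn finally place methyl on the C3 Re face of the ring B arm, and the sequence comes back to the route at 24. Only one ionisable phosphate is present at a time and each is used at once.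

Step 12. Oxidative addition into the electron-rich aryl chloride may be slow, so that protodechlorination competes or the Z enoate isomerises during prolonged heating. Fallback: the polarity of the second coupling is reversed. Setting out from E triflate 17, Miyaura borylation (B2pin2, PdCl2(dppf), K2CO3, 1,4-dioxane, 80 °C) should give with retention the alkenyl boronate F9, in which boron is trans to the ester. Suzuki–Miyaura coupling of F9 with aryl chloride 18 (Pd(OAc)2, SPhos, K3PO4, toluene/H2O, 80 °C) then comes back to the route at diester 20 without passing through 19.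

Step 17. The Brønsted acid may protonate the trisubstituted olefins (hydration or cation–olefin cyclisation) before all three acetals are cleaved, or the pyrogallol-type ring may oxidise. Fallback: the MOM groups are exchanged for silyl groups without protic acid. Setting out from 24, TMSOTf and 2,2′-bipyridyl in MeCN at 0 °C should convert the three aryl MOM ethers into the tris(trimethylsilyl) ether F10, and addition of water then hydrolyses the aryl silyl ethers and comes back to the route at target 25.

**Further compounds**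

F1 | step 16 | ethyl (2E,6E)-3-{4-[5-chloro-2,3-bis(methoxymethoxy)phenoxy]-3-(methoxymethoxy)phenyl}-7,11-dimethyldodeca-2,6,10-trienoate | CCOC(=O)/C=C(/c1ccc(Oc2cc(Cl)cc(OCOC)c2OCOC)c(OCOC)c1)CC/C=C(\C)CCC=C(C)C
F2 | step 16 | (2E,6E)-3-{4-[5-chloro-2,3-bis(methoxymethoxy)phenoxy]-3-(methoxymethoxy)phenyl}-7,11-dimethyldodeca-2,6,10-trien-1-ol | OC/C=C(/c1ccc(Oc2cc(Cl)cc(OCOC)c2OCOC)c(OCOC)c1)CC/C=C(\C)CCC=C(C)C
F3 | step 16 | diethyl (2E,6E)-3-{4-[5-chloro-2,3-bis(methoxymethoxy)phenoxy]-3-(methoxymethoxy)phenyl}-7,11-dimethyldodeca-2,6,10-trien-1-yl phosphate | CCOP(=O)(OCC)OC/C=C(/c1ccc(Oc2cc(Cl)cc(OCOC)c2OCOC)c(OCOC)c1)CC/C=C(\C)CCC=C(C)C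
F4 | step 16 | 5-chloro-1,2-bis(methoxymethoxy)-3-{2-(methoxymethoxy)-4-[(3R,6E)-3,7,11-trimethyldodeca-1,6,10-trien-3-yl]phenoxy}benzene | C=C[C@@](C)(CC/C=C(\C)CCC=C(C)C)c1ccc(Oc2cc(Cl)cc(OCOC)c2OCOC)c(OCOC)c1
F5 | step 16 | 2-[3,4-bis(methoxymethoxy)-5-{2-(methoxymethoxy)-4-[(3R,6E)-3,7,11-trimethyldodeca-1,6,10-trien-3-yl]phenoxy}phenyl]-4,4,5,5-tetramethyl-1,3,2-dioxaborolane | C=C[C@@](C)(CC/C=C(\C)CCC=C(C)C)c1ccc(Oc2cc(B3OC(C)(C)C(C)(C)O3)cc(OCOC)c2OCOC)c(OCOC)c1
F6 | step 16 | ethyl (2E,6E)-3-[3,4-bis(methoxymethoxy)-5-{2-(methoxymethoxy)-4-[(3R,6E)-3,7,11-trimethyldodeca-1,6,10-trien-3-yl]phenoxy}phenyl]-7,11-dimethyldodeca-2,6,10-trienoate | C=C[C@@](C)(CC/C=C(\C)CCC=C(C)C)c1ccc(Oc2cc(/C(CC/C=C(\C)CCC=C(C)C)=C/C(=O)OCC)cc(OCOC)c2OCOC)c(OCOC)c1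
F7 | step 16 | (2E,6E)-3-[3,4-bis(methoxymethoxy)-5-{2-(methoxymethoxy)-4-[(3R,6E)-3,7,11-trimethyldodeca-1,6,10-trien-3-yl]phenoxy}phenyl]-7,11-dimethyldodeca-2,6,10-trien-1-ol | C=C[C@@](C)(CC/C=C(\C)CCC=C(C)C)c1ccc(Oc2cc(/C(CC/C=C(\C)CCC=C(C)C)=C/CO)cc(OCOC)c2OCOC)c(OCOC)c1
F8 | step 16 | diethyl (2E,6E)-3-[3,4-bis(methoxymethoxy)-5-{2-(methoxymethoxy)-4-[(3R,6E)-3,7,11-trimethyldodeca-1,6,10-trien-3-yl]phenoxy}phenyl]-7,11-dimethyldodeca-2,6,10-trien-1-yl phosphate | C=C[C@@](C)(CC/C=C(\C)CCC=C(C)C)c1ccc(Oc2cc(/C(CC/C=C(\C)CCC=C(C)C)=C/COP(=O)(OCC)OCC)cc(OCOC)c2OCOC)c(OCOC)c1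
F9 | step 12 | ethyl (2Z,6E)-7,11-dimethyl-3-(4,4,5,5-tetramethyl-1,3,2-dioxaborolan-2-yl)dodeca-2,6,10-trienoate | CCOC(=O)/C=C(/B1OC(C)(C)C(C)(C)O1)CC/C=C(\C)CCC=C(C)C
F10 | step 17 | tris(trimethylsilyl) ether of 25 | C=C[C@@](C)(CC/C=C(\C)CCC=C(C)C)c1ccc(Oc2cc([C@](C)(C=C)CC/C=C(\C)CCC=C(C)C)cc(O[Si](C)(C)C)c2O[Si](C)(C)C)c(O[Si](C)(C)C)c1
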